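## Retrosynthetic overview
1. Target ⇒ its 5-O-benzyl ether, cleaved last by neutral hydrogenolysis. The benzyl group blocks the C5 oxygen, so the lactone can only close on the oxygen next to the acyl group.
2. 5-O-benzyl ether ⇒ a 3-substituted 4-benzyloxy-6-methyl-2-pyrone + methyl 3-(4-methoxyphenyl)propanoate. The cuts are C8–C(=O), C8–C8a and O1–C2. Phloroglucinol ring A and the δ-lactone are built together from the pyrone carbons by a polyketide-type Claisen recyclisation.
3. Pyrone ester ⇒ triacetic acid lactone + cinnamaldehyde. The C4–C4a bond and the S centre come from an enantioselective carbene-catalysed oxidative annulation, followed by methanolysis and O-benzylation.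
4. Ring order: a sacrificial dihydropyranone is made and opened in step 1. In step 3 the purchased pyrone ring is opened, then ring A forms, then the δ-lactone, all in one operation. Both aryl rings are bought.

Assumption: the sense of induction of the chiral triazolium salt on this enol is taken by analogy. Both antipodes are sold, and the one that gives the 4S series is used (checked by X-ray of the benzyl ether or by CD of the final product).

## Route

Step 1
Reactants: 1 4-hydroxy-6-methyl-2H-pyran-2-one (triacetic acid lactone); 2 (E)-cinnamaldehyde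
Product: 4 methyl (3S)-3-(4-hydroxy-6-methyl-2-oxo-2H-pyran-3-yl)-3-phenylpropanoate, via bicyclic enol lactone 3 (not isolated)
Conditions: 2 (1.3 equiv), aminoindanol-derived N-mesityl triazolium chloride (10 mol %, antipode giving 4S), iPr2NEt (20 mol %), 3,3',5,5'-tetra-tert-butyldiphenoquinone (1.1 equiv), THF–toluene, 40 °C; then MeOH (20 equiv), DMAP (10 mol %), 23 °C
Reagents that add atoms: methanol, CO
Why: Oxidative N-heterocyclic-carbene catalysis (acyl azolium activation) makes 2 a chiral cinnamoyl electrophile, the stable enol 1 adds through C3 to the Si face of the β-carbon (Michael addition–lactonisation, Coates–Claisen-type annulation) and sets C4 as S, and the activated enol lactone 3 is then opened by DMAP-catalysed methanolysis without touching the stereocentre.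

Step 2
Reactants: 4 methyl (3S)-3-(4-hydroxy-6-methyl-2-oxo-2H-pyran-3-yl)-3-phenylpropanoate
Product: 5 methyl (3S)-3-[4-(benzyloxy)-6-methyl-2-oxo-2H-pyran-3-yl]-3-phenylpropanoate
Conditions: BnBr (1.2 equiv), K2CO3 (1.5 equiv), DMF, 23–40 °C
Reagents that add atoms: benzyl bromide, BrCc1ccccc1
Why: Williamson-type O-alkylation of the vinylogous acid (pKa about 5) goes to O4 because C3 carries a bulky secondary alkyl group, the ether becomes the C5–O block that later leaves a single phenol beside the side chain, and the stereocentre is not involved.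

Step 3
Reactants: 5 methyl (3S)-3-[4-(benzyloxy)-6-methyl-2-oxo-2H-pyran-3-yl]-3-phenylpropanoate; 6 methyl 3-(4-methoxyphenyl)propanoate
Product: 10 (4S)-5-(benzyloxy)-7-hydroxy-8-[3-(4-methoxyphenyl)propanoyl]-4-phenylchroman-2-one, via acylated pyrone 7 (not isolated), via open-chain enol ether diester 8 (not isolated), via acylresorcinol methyl ester 9 (not isolated)
Conditions: LiN(SiMe3)2 (2.4 equiv), THF, −78 °C; 6 (2 equiv), −78 → 0 °C; then Mg(OMe)2 (5 equiv) in MeOH, 65 °C; then 2 M HCl, extraction into toluene, TsOH·H2O (10 mol %), 100 °C (−MeOH)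
Reagents that add atoms: magnesium methoxide, C[O-].C[O-].[Mg+2] (its methoxy group is carried only by 8 and leaves again as methanol; no reagent atom other than hydrogen stays in 10)
Why: Proposed new method: the amide base deprotonates the 6-methyl group (vinylogous ester, C3 blocked) and the dienolate is acylated by 6 (Claisen condensation) to the enolate of 7; methoxide, helped by magnesium chelation, opens the pyrone at C2 to 8, whose former ring double bond holds the new ester and the β-diketonate chain cis; the doubly activated carbon then attacks that ester (Dieckmann-type Claisen cyclisation) and enolisation to the arene makes ring A (9) irreversibly; acid finally lets the only phenol flanking the side chain displace methanol to close the δ-lactone, so two rings form in one operation with fixed regiochemistry; C4 stays S because C4a is sp2 throughout and no retro-Michael path exists; the closest known reactions are the biomimetic Mg(OMe)2- or KOH/MeOH-induced recyclisation of 6-(2-oxoalkyl)-4-methoxy-2-pyrones to 2-acyl-5-methoxyresorcinols, the γ-acylation of 6-methyl-2-pyrone dienolates, and the acid lactonisation of 3-(2-hydroxyaryl)propanoates.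

Step 4
Reactants: 10 (4S)-5-(benzyloxy)-7-hydroxy-8-[3-(4-methoxyphenyl)propanoyl]-4-phenylchroman-2-one
Product: 11 (4S)-5,7-dihydroxy-8-[3-(4-methoxyphenyl)propanoyl]-4-phenylchroman-2-one (target)
Conditions: H2 (1 atm), palladium on carbon (Pd/C, 10 wt % Pd, 5 mol %), EtOAc, 23 °C
Reagents that add atoms: none
Why: Catalytic hydrogenolysis cleaves the aryl benzyl ether under neutral conditions, the chelated aryl ketone, lactone and anisole survive, the absence of acid or base keeps the lactone from migrating to the freed C5–OH, and the stereocentre is untouched.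

## Compound list
1 | 4-hydroxy-6-methyl-2H-pyran-2-one | CC1=CC(O)=CC(=O)O1 | starting material
2 | (E)-cinnamaldehyde | O=C/C=C/c1ccccc1 | starting material
3 | (4S)-7-methyl-4-phenyl-3,4-dihydro-2H,5H-pyrano[4,3-b]pyran-2,5-dione | O=C1C[C@@H](c2ccccc2)C2=C(O1)C=C(C)OC2=O | intermediate
4 | methyl (3S)-3-(4-hydroxy-6-methyl-2-oxo-2H-pyran-3-yl)-3-phenylpropanoate | COC(=O)C[C@@H](c1ccccc1)C1=C(O)C=C(C)OC1=O | intermediate
5 | methyl (3S)-3-[4-(benzyloxy)-6-methyl-2-oxo-2H-pyran-3-yl]-3-phenylpropanoate | COC(=O)C[C@@H](c1ccccc1)C1=C(OCc2ccccc2)C=C(C)OC1=O | intermediate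
6 | methyl 3-(4-methoxyphenyl)propanoate | COC(=O)CCc1ccc(OC)cc1 | starting material
7 | methyl (3S)-3-{4-(benzyloxy)-6-[4-(4-methoxyphenyl)-2-oxobutyl]-2-oxo-2H-pyran-3-yl}-3-phenylpropanoate | COC(=O)C[C@@H](c1ccccc1)C1=C(OCc2ccccc2)C=C(CC(=O)CCc2ccc(OC)cc2)OC1=O | intermediate
8 | dimethyl (2E,3S)-2-[1-(benzyloxy)-7-(4-methoxyphenyl)-3,5-dioxoheptylidene]-3-phenylpentanedioate | COC(=O)C[C@@H](c1ccccc1)/C(C(=O)OC)=C(\OCc1ccccc1)CC(=O)CC(=O)CCc1ccc(OC)cc1 | intermediate
9 | methyl (3S)-3-{6-(benzyloxy)-2,4-dihydroxy-3-[3-(4-methoxyphenyl)propanoyl]phenyl}-3-phenylpropanoate | COC(=O)C[C@@H](c1ccccc1)c1c(OCc2ccccc2)cc(O)c(C(=O)CCc2ccc(OC)cc2)c1O | intermediate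
10 | (4S)-5-(benzyloxy)-7-hydroxy-8-[3-(4-methoxyphenyl)propanoyl]-4-phenylchroman-2-one | O=C1C[C@@H](c2ccccc2)c2c(OCc3ccccc3)cc(O)c(C(=O)CCc3ccc(OC)cc3)c2O1 | intermediate
11 | (4S)-5,7-dihydroxy-8-[3-(4-methoxyphenyl)propanoyl]-4-phenylchroman-2-one | COc1ccc(CCC(=O)c2c(O)cc(O)c3c2OC(=O)C[C@H]3c2ccccc2)cc1 | target

## Step count and risks
Total steps: 4. Longest linear sequence: 4 (1 → 4 → 5 → 10 → 11).

**Step 3 (highest risk).**
- The dienolate may attack the side-chain ester of a second molecule of 5.
- The hindered pyrone may open slowly.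
- Methoxide may exchange with the benzyloxy group.
- The open chain may close to a γ-pyrone instead of the arene.

Fallback, from 6 back to 10, with ring A bought instead of built. Compound 6 is saponified (LiOH, THF–water) to 3-(4-methoxyphenyl)propanoic acid F1. F1 acylates phloroglucinol (BF3·OEt2, 80 °C) to 1-(2,4,6-trihydroxyphenyl)-3-(4-methoxyphenyl)propan-1-one F2. The unchelated para hydroxyl is benzylated selectively (BnBr 1 equiv, K2CO3, acetone) to 1-[4-(benzyloxy)-2,6-dihydroxyphenyl]-3-(4-methoxyphenyl)propan-1-one F3. F3 is then annulated with 2 under the oxidative triazolium conditions of step 1. Only the hydroxyl beside the acyl group can lactonise, which gives 10.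

**Step 1.**
- The ee or the sense of induction on this enol may be poor.
- The reaction may stop at O-acylation.

Fallback, from 1 and 2 back to 3, by iminium instead of acyl azolium activation. α,α-Diphenylprolinol trimethylsilyl ether (antipode giving 4S) with benzoic acid in CH2Cl2 adds 1 to 2. The product is (4S)-2-hydroxy-7-methyl-4-phenyl-3,4-dihydro-2H,5H-pyrano[4,3-b]pyran-5-one F4. TEMPO/PhI(OAc)2 oxidises F4 to 3, and methanolysis continues as in the route.

**Step 2.** The ambident pyronolate may be alkylated at O2 (giving the γ-pyrone isomer) or at C3.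

Fallback, from 4 back to 5, by redox condensation instead of enolate alkylation. A Mitsunobu reaction of 4 with benzyl alcohol (PPh3, DIAD, THF, 0 °C) uses the acidic 4-OH as pronucleophile under neutral conditions, so no free pyronolate is present. This fallback makes no compound outside the list (F0).

## Further compounds
F1 | step 3 | 3-(4-methoxyphenyl)propanoic acid | COc1ccc(CCC(=O)O)cc1
F2 | step 3 | 1-(2,4,6-trihydroxyphenyl)-3-(4-methoxyphenyl)propan-1-one | COc1ccc(CCC(=O)c2c(O)cc(O)cc2O)cc1
F3 | step 3 | 1-[4-(benzyloxy)-2,6-dihydroxyphenyl]-3-(4-methoxyphenyl)propan-1-one | COc1ccc(CCC(=O)c2c(O)cc(OCc3ccccc3)cc2O)cc1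
F4 | step 1 | (4S)-2-hydroxy-7-methyl-4-phenyl-3,4-dihydro-2H,5H-pyrano[4,3-b]pyran-5-one | OC1C[C@@H](c2ccccc2)C2=C(O1)C=C(C)OC2=O
F0 | step 2 | none | none
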